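**Retrosynthetic overview**

1. 12 ⇐ chromane-7,8-dione 11 ⇐ open-chain o-quinone 10 ⇐ monophenol 9. The dihydropyran ring, the only ring that is made, is closed last at the aryl C8a–O1 bond, in one pot that also installs the C8 oxygen.
2. Enabling feature: O1, O–C8 and O–C7 sit on three adjacent carbons of the benzene ring, so the C7/C8 catechol is the reduced form of an o-quinone in which C8a is the δ-carbon of the C7 carbonyl. The only other carbon the tether can reach, C5, carries the methyl group, and the para position of the phenol is occupied by the tether.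
3. 9 ⇐ C4–C4a bond by hydroboration/B-alkyl Suzuki coupling of (S)-geranyllinalool 4 with silyl-protected 4-bromo-3-methylphenol 6.
4. 4 ⇐ (2S,3S)-2,3-epoxygeranylgeraniol 2 ⇐ all-E geranylgeraniol 1. Asymmetric epoxidation sets the future C2, which no later step touches; both E-alkenes are bought with 1.

Key step: step 7

Remark: the quaternary carbon C2 of the target is (S) by CIP (O > C3 > side-chain CH2 > CH3); chromane numbering (O1, C2 … C8a) is used throughout, and 1 and 5 are taken as commercial.

**Step 1**
Reactants: 1 (2E,6E,10E)-geranylgeraniol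
Product: 2 (2S,3S)-2,3-epoxygeranylgeraniol, i.e. [(2S,3S)-3-methyl-3-[(3E,7E)-4,8,12-trimethyltrideca-3,7,11-trien-1-yl]oxiran-2-yl]methanol
Conditions: Ti(OiPr)4 (10 mol%), L-(+)-diethyl tartrate (12 mol%), t-BuOOH, 4 Å MS, CH2Cl2, −20 °C
Reagents that add atoms: tert-butyl hydroperoxide, CC(C)(C)OO
Why: Katsuki–Sharpless asymmetric epoxidation acts only on the titanium-bound allylic-alcohol alkene, and with L-(+)-tartrate an (E)-3,3-disubstituted allylic alcohol of the geraniol type should give the (2S,3S)-epoxide, which fixes the configuration of the future C2.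

**Step 2**
Reactants: 2 (2S,3S)-2,3-epoxygeranylgeraniol
Product: 3 (2R,3S)-2-(iodomethyl)-3-methyl-3-[(3E,7E)-4,8,12-trimethyltrideca-3,7,11-trien-1-yl]oxirane
Conditions: I2, PPh3, imidazole, Et2O/MeCN, 0 °C
Reagents that add atoms: iodine, II
Why: Appel-type iodination of the primary alcohol under near-neutral conditions should leave the epoxide and both stereocentres untouched (the C2 descriptor changes to R only through CIP priority).

**Step 3**
Reactants: 3 epoxy iodide
Product: 4 (S)-geranyllinalool, i.e. (3S,6E,10E)-3,7,11,15-tetramethylhexadeca-1,6,10,14-tetraen-3-ol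
Conditions: activated Zn dust, EtOH, 70 °C
Reagents that add atoms: none
Why: zinc insertion into the C–I bond followed by β-elimination (reductive epoxide opening) breaks only the secondary C–O bond, so the tertiary carbinol centre should be delivered unchanged as the (S)-vinyl carbinol.

**Step 4**
Reactants: 5 4-bromo-3-methylphenol
Product: 6 (4-bromo-3-methylphenoxy)triisopropylsilane
Conditions: TIPSCl, imidazole, DMF, rt
Reagents that add atoms: triisopropylsilyl chloride, CC(C)[Si](Cl)(C(C)C)C(C)C
Why: standard silylation of a phenol; the bulky TIPS aryl ether is chosen because it should survive the aqueous base of the coupling step.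

**Step 5**
Reactants: 4 (S)-geranyllinalool; 6 (4-bromo-3-methylphenoxy)triisopropylsilane
Product: 8 (3S,6E,10E)-1-[2-methyl-4-(triisopropylsilyloxy)phenyl]-3,7,11,15-tetramethylhexadeca-6,10,14-trien-3-ol, via B-alkyl-9-BBN adduct 7 (not isolated)
Conditions: 9-BBN (2.2 equiv), THF, 0 °C to rt; then 6, Pd(OAc)2 (5 mol%), SPhos (10 mol%), 3 M aq. K3PO4, 60 °C
Reagents that add atoms: none
Why: 9-BBN should hydroborate the monosubstituted vinyl group anti-Markovnikov and far faster than the trisubstituted alkenes (one equivalent is consumed by the tertiary hydroxyl), and the B-alkyl Suzuki–Miyaura coupling then forms the C4–C4a bond without involving the carbinol centre.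

**Step 6**
Reactants: 8 silyl ether
Product: 9 4-[(3S,6E,10E)-3-hydroxy-3,7,11,15-tetramethylhexadeca-6,10,14-trien-1-yl]-3-methylphenol
Conditions: TBAF (1.1 equiv), AcOH (1.1 equiv), THF, 0 °C
Reagents that add atoms: none
Why: fluoride-mediated cleavage of the aryl Si–O bond, buffered so that no free phenoxide is exposed to air, should not affect the alkenes or the tertiary alcohol.

**Step 7**
Reactants: 9 monophenol carbinol
Product: 12 (2S)-2,5-dimethyl-2-[(3E,7E)-4,8,12-trimethyltrideca-3,7,11-trien-1-yl]chromane-7,8-diol, via open-chain o-quinone 10 (not isolated), via chromane-7,8-dione 11 (not isolated)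
Conditions: IBX (2.2 equiv), DMF, rt, Ar, dark; then aq. Na2S2O4, EtOAc, rt
Reagents that add atoms: 2-iodoxybenzoic acid (IBX), O=C1OI(=O)(O)c2ccccc12
Why: Proposed new method: IBX should bind the phenol as an aryloxy-λ5-iodane and transfer oxygen to the less hindered ortho carbon (future C8, next to a ring C–H and not to the methyl) to give o-quinone 10, which is the known IBX ortho-oxygenation of phenols; the C2 hydroxyl should then add to C8a, the δ-carbon of the C7 carbonyl's dienone, and enolisation of the adduct restores the aromatic ring, so the closure is a thermodynamically driven intramolecular 1,6-oxa-conjugate addition. The closest known reactions are the intramolecular additions of amines and carboxylates to catechol-derived o-quinones and the intermolecular 1,6-additions of thiols; addition of a tertiary alcohol in this sense is not established, hence the label. The ring closes in a 6-endo-trig mode on the C4a=C8a bond, assisted by the fully substituted carbinol carbon. No new stereocentre is formed and C2 keeps its S configuration because none of its bonds is broken. The first-formed catechol is more electron-rich than 10 and would be oxidised by it, so the second equivalent of IBX is meant to carry all material to the single quinone 11, which dithionite reduces to 12. Selectivity needed: oxygenation only ortho (the para position is blocked by the tether) and on the unhindered side, O-addition only at C8a (addition at methyl-bearing C5 cannot aromatise and should revert), and no reaction of the alkenes or the tertiary alcohol with IBX at room temperature.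

**Compound list**

1 | (2E,6E,10E)-geranylgeraniol | CC(C)=CCC/C(C)=C/CC/C(C)=C/CC/C(C)=C/CO | starting material
2 | (2S,3S)-2,3-epoxygeranylgeraniol | CC(C)=CCC/C(C)=C/CC/C(C)=C/CC[C@]1(C)O[C@H]1CO | intermediate
3 | (2R,3S)-2-(iodomethyl)-3-methyl-3-[(3E,7E)-4,8,12-trimethyltrideca-3,7,11-trien-1-yl]oxirane | CC(C)=CCC/C(C)=C/CC/C(C)=C/CC[C@]1(C)O[C@H]1CI | intermediate
4 | (S)-geranyllinalool, (3S,6E,10E)-3,7,11,15-tetramethylhexadeca-1,6,10,14-tetraen-3-ol | CC(C)=CCC/C(C)=C/CC/C(C)=C/CC[C@@](O)(C)C=C | intermediate
5 | 4-bromo-3-methylphenol | Cc1cc(O)ccc1Br | starting material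
6 | (4-bromo-3-methylphenoxy)triisopropylsilane | Cc1cc(O[Si](C(C)C)(C(C)C)C(C)C)ccc1Br | intermediate
7 | (3R,6E,10E)-1-(9-borabicyclo[3.3.1]nonan-9-yl)-3,7,11,15-tetramethylhexadeca-6,10,14-trien-3-ol (same spatial arrangement as 4) | CC(C)=CCC/C(C)=C/CC/C(C)=C/CC[C@@](O)(C)CCB1C2CCCC1CCC2 | intermediate (not isolated)
8 | (3S,6E,10E)-1-[2-methyl-4-(triisopropylsilyloxy)phenyl]-3,7,11,15-tetramethylhexadeca-6,10,14-trien-3-ol | CC(C)=CCC/C(C)=C/CC/C(C)=C/CC[C@@](O)(C)CCc1ccc(O[Si](C(C)C)(C(C)C)C(C)C)cc1C | intermediate
9 | 4-[(3S,6E,10E)-3-hydroxy-3,7,11,15-tetramethylhexadeca-6,10,14-trien-1-yl]-3-methylphenol | CC(C)=CCC/C(C)=C/CC/C(C)=C/CC[C@@](O)(C)CCc1ccc(O)cc1C | intermediate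
10 | 4-[(3S,6E,10E)-3-hydroxy-3,7,11,15-tetramethylhexadeca-6,10,14-trien-1-yl]-5-methylcyclohexa-3,5-diene-1,2-dione | CC(C)=CCC/C(C)=C/CC/C(C)=C/CC[C@@](O)(C)CCC1=CC(=O)C(=O)C=C1C | intermediate (not isolated)
11 | (2S)-2,5-dimethyl-2-[(3E,7E)-4,8,12-trimethyltrideca-3,7,11-trien-1-yl]-3,4-dihydro-2H-chromene-7,8-dione | CC(C)=CCC/C(C)=C/CC/C(C)=C/CC[C@@]1(C)CCC2=C(O1)C(=O)C(=O)C=C2C | intermediate (not isolated)
12 | (2S)-2,5-dimethyl-2-[(3E,7E)-4,8,12-trimethyltrideca-3,7,11-trien-1-yl]chromane-7,8-diol | CC(C)=CCC/C(C)=C/CC/C(C)=C/CC[C@@]1(C)CCc2c(C)cc(O)c(O)c2O1 | target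

**Step count and risks**

Total step count: 7. Longest linear sequence: 6 steps (1, 2, 3, 5, 6, 7 from geranylgeraniol); the aryl branch is one step (4) before the coupling.

Steps most likely to fail:

1. Step 7 (Proposed new method). The tertiary hydroxyl may add to the o-quinone more slowly than the quinone tautomerises to a quinone methide or oligomerises, and oxygen transfer may occur partly at the hindered ortho position. Fallback with known chemistry, forming the same C8a–O1 bond by Pd-catalysed aryl C–O coupling; it sets out from 4 and returns at 11. Commercial 3-bromo-5-methylphenol would be iodinated para to the hydroxyl (NIS, cat. TsOH, MeCN) to 3-bromo-4-iodo-5-methylphenol F1 and silylated (TIPSCl, imidazole, DMF) to (3-bromo-4-iodo-5-methylphenoxy)triisopropylsilane F2. Borane 7, made from 4 as in step 5, would be coupled selectively at the C–I bond (Pd(dppf)Cl2, aq. K3PO4, THF, rt to 40 °C) to the bromo carbinol F3. Intramolecular Buchwald-type etherification of the tertiary alcohol onto the aryl bromide (Pd(OAc)2, 2-(di-tert-butylphosphino)-1,1'-binaphthyl, Cs2CO3, toluene, 80 °C) should give the silyl-protected chromanol F4, and TBAF/AcOH the 7-hydroxy-5-methylchromane F5. IBX (1.1 equiv, DMF, rt) should then oxygenate the ortho position C8 (C6 is shielded by the 5-methyl group; para is ring-fused) to give 11, which dithionite reduces to 12 as in step 7.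

2. Step 5. The free tertiary hydroxyl consumes borane, and transmetalation of the hindered alkylborane onto an electron-rich arylpalladium species may be slow, so protodeboronation or incomplete coupling may result. Fallback that replaces the sp3–sp2 coupling by a Heck reaction; it sets out from 4 and 6 and returns at 8. Heck coupling of the vinyl carbinol 4 with 6 (Pd(OAc)2, P(o-tol)3, Et3N, DMF, 90 °C) should give the (E)-styrenyl carbinol F6. Diimide (2-nitrobenzenesulfonyl hydrazide, Et3N, CH2Cl2, rt) should then reduce the disubstituted styrenyl alkene in preference to the trisubstituted alkenes to give 8.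

3. Step 3. Zinc insertion may be sluggish, and iodide-induced opening or solvolysis of the epoxide may compete with the reductive elimination. Fallback by carbonyl transposition; it sets out from 2 and returns at 4. Parikh–Doering oxidation of 2 (SO3·pyridine, DMSO, Et3N, CH2Cl2, 0 °C) should give the epoxy aldehyde F7. Wharton transposition (N2H4·H2O, cat. AcOH, MeOH, 0 °C to rt) should then deliver 4 with the tertiary C–O bond intact.

**Further compounds**

F1 | step 7 | 3-bromo-4-iodo-5-methylphenol | Cc1cc(O)cc(Br)c1I
F2 | step 7 | (3-bromo-4-iodo-5-methylphenoxy)triisopropylsilane | Cc1cc(O[Si](C(C)C)(C(C)C)C(C)C)cc(Br)c1I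
F3 | step 7 | (3S,6E,10E)-1-[2-bromo-6-methyl-4-(triisopropylsilyloxy)phenyl]-3,7,11,15-tetramethylhexadeca-6,10,14-trien-3-ol | CC(C)=CCC/C(C)=C/CC/C(C)=C/CC[C@@](O)(C)CCc1c(C)cc(O[Si](C(C)C)(C(C)C)C(C)C)cc1Br
F4 | step 7 | triisopropyl{[(2S)-2,5-dimethyl-2-[(3E,7E)-4,8,12-trimethyltrideca-3,7,11-trien-1-yl]chroman-7-yl]oxy}silane | CC(C)=CCC/C(C)=C/CC/C(C)=C/CC[C@@]1(C)CCc2c(C)cc(O[Si](C(C)C)(C(C)C)C(C)C)cc2O1
F5 | step 7 | (2S)-2,5-dimethyl-2-[(3E,7E)-4,8,12-trimethyltrideca-3,7,11-trien-1-yl]chroman-7-ol | CC(C)=CCC/C(C)=C/CC/C(C)=C/CC[C@@]1(C)CCc2c(C)cc(O)cc2O1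
F6 | step 5 | (1E,3S,6E,10E)-1-[2-methyl-4-(triisopropylsilyloxy)phenyl]-3,7,11,15-tetramethylhexadeca-1,6,10,14-tetraen-3-ol | CC(C)=CCC/C(C)=C/CC/C(C)=C/CC[C@@](O)(C)/C=C/c1ccc(O[Si](C(C)C)(C(C)C)C(C)C)cc1C
F7 | step 3 | (2R,3S)-3-methyl-3-[(3E,7E)-4,8,12-trimethyltrideca-3,7,11-trien-1-yl]oxirane-2-carbaldehyde | CC(C)=CCC/C(C)=C/CC/C(C)=C/CC[C@]1(C)O[C@H]1C=O
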